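**Plan**

- Numbering of target 12 (7-oxabicyclo[4.1.0]hept-4-ene): O7, C1 (quaternary, CH2OBz), C2 (OMe), C3 (OBz), C4=C5, C6 (oxirane CH).
- Cuts: (a) the CH2O–benzoate and the fused oxirane, traced by a Payne rearrangement to a temporary spiro-oxirane on C1 plus a free C6 hydroxyl; (b) the ring bond C5–C6, cut to a Z-iodoalkene and an aldehyde; (c) the spiro-oxirane to a 2-substituted allyl alcohol; (d) C2–C3 to (Z)-3-iodoacrolein and a γ-methoxyallylborane.
- Forward order: chain C5–C4–C3–C2–C1 first, then the spiro-oxirane, then the carbocycle (C5–C6), then the fused oxirane by oxirane migration, then the second benzoate.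
- Enabling feature: C6 is an oxygen-bearing CH bonded to the cis-alkene carbon C5 (retron of an alkenylmetal adding to an aldehyde), and O7–C1–CH2O is a 2,3-epoxy alcohol, the Payne isomer of a spiro-oxirane at C1 with an alkoxide on C6.
- Stereochemistry: C2/C3 from the (+)-α-pinene-derived Z-γ-methoxyallylborane (syn, reagent control); C1 from D-(−)-tartrate in the Sharpless epoxidation, inverted in the Payne step; C6 from Felkin–Anh addition anti to the oxirane C–O bond.

Key step: step 7

Remark: aldehyde 2 is assumed to be used as a cold solution directly after its preparation, because it isomerises to the E isomer on storage.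

Step 1
Reactants: 1 ethyl (2Z)-3-iodoprop-2-enoate
Product: 2 (2Z)-3-iodoprop-2-enal
Conditions: iBu2AlH (1.0 equiv), CH2Cl2, −78 °C; then MeOH, aq. potassium sodium tartrate (KNaC4H4O6), cold
Reagents that add atoms: none
Why: Partial reduction of an ester with iBu2AlH at −78 °C stops at the aluminium hemiacetal, which gives the aldehyde on cold work-up, and the Z geometry of the iodoalkene should survive because no acid or heat is applied (ester-to-aldehyde reduction).

Step 2
Reactants: 2 (2Z)-3-iodoprop-2-enal; 3 3-methoxy-2-methylprop-1-ene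
Product: 5 (1Z,3R,4R)-1-iodo-4-methoxy-5-methylhexa-1,5-dien-3-ol, via (Z)-3-methoxy-2-methylallyl-diisopinocampheylborane 4 (not isolated)
Conditions: 3, sBuLi, THF, −78 °C; (−)-Ipc2BOMe; BF3·OEt2; then 2, −78 °C; NaOH, H2O2, 0 °C to rt
Reagents that add atoms: none
Why: Brown asymmetric γ-alkoxyallylboration, in which lithiation of the allylic OCH2 group gives the chelated Z-methoxyallyl anion, whose Z-allylborane 4 adds to the aldehyde through a chair Zimmerman–Traxler transition state, so that the Z geometry sets the 3,4-syn relation and the (+)-α-pinene-derived isopinocampheyl groups direct attack to the Si face of the aldehyde, which should give (3R,4R).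

Step 3
Reactants: 5 (1Z,3R,4R)-1-iodo-4-methoxy-5-methylhexa-1,5-dien-3-ol
Product: 6 (1Z,3R,4R)-1-iodo-4-methoxy-5-methylhexa-1,5-dien-3-yl benzoate
Conditions: BzCl, pyridine, DMAP (cat.), CH2Cl2, 0 °C to rt
Reagents that add atoms: benzoyl chloride, O=C(Cl)c1ccccc1
Why: DMAP-catalysed acylation of the only hydroxyl group installs the C3 benzoate of the target, which also serves as the protecting group through steps 4 to 7.

Step 4
Reactants: 6 (1Z,3R,4R)-1-iodo-4-methoxy-5-methylhexa-1,5-dien-3-yl benzoate
Product: 7 (1Z,3R,4R)-5-(hydroxymethyl)-1-iodo-4-methoxyhexa-1,5-dien-3-yl benzoate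
Conditions: SeO2 (cat.), tBuOOH, CH2Cl2, rt
Reagents that add atoms: selenium dioxide, O=[Se]=O (delivers the oxygen); tert-butyl hydroperoxide, CC(C)(C)OO (terminal oxygen source)
Why: Allylic oxidation with SeO2 (Riley oxidation, catalytic with tBuOOH) proceeds by an ene reaction and a [2,3]-sigmatropic shift at the electron-rich 1,1-disubstituted alkene, where the methyl C–H should react in preference to the methine C–H that is deactivated by the methoxy group, while the iodoalkene is too electron-poor to react.

Step 5
Reactants: 7 (1Z,3R,4R)-5-(hydroxymethyl)-1-iodo-4-methoxyhexa-1,5-dien-3-yl benzoate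
Product: 8 (1S,2R,3Z)-1-[(2R)-2-(hydroxymethyl)oxiran-2-yl]-4-iodo-1-methoxybut-3-en-2-yl benzoate
Conditions: Ti(OiPr)4 (cat.), D-(−)-diethyl tartrate (cat.), tBuOOH, 4 Å molecular sieves, CH2Cl2, −20 °C
Reagents that add atoms: tert-butyl hydroperoxide, CC(C)(C)OO
Why: Sharpless asymmetric epoxidation of a 2-substituted allylic alcohol, in which the titanium tartrate complex binds the primary hydroxyl and D-(−)-diethyl tartrate delivers the oxygen to the face that gives the (R)-oxirane (reagent control, the sense known from the 2-methylglycidol series), the iodoalkene being left untouched.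

Step 6
Reactants: 8 (1S,2R,3Z)-1-[(2R)-2-(hydroxymethyl)oxiran-2-yl]-4-iodo-1-methoxybut-3-en-2-yl benzoate
Product: 9 (1S,2R,3Z)-1-[(2R)-2-formyloxiran-2-yl]-4-iodo-1-methoxybut-3-en-2-yl benzoate
Conditions: Dess–Martin periodinane, NaHCO3, CH2Cl2, 0 °C to rt
Reagents that add atoms: none
Why: Dess–Martin oxidation of the primary alcohol under bicarbonate buffering gives an aldehyde that has no α-hydrogen and therefore cannot epimerise or eliminate.

Step 7
Reactants: 9 (1S,2R,3Z)-1-[(2R)-2-formyloxiran-2-yl]-4-iodo-1-methoxybut-3-en-2-yl benzoate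
Product: 10 (3S,4S,5R,8R)-8-hydroxy-4-methoxy-1-oxaspiro[2.5]oct-6-en-5-yl benzoate
Conditions: CrCl2 (20 mol %), NiCl2·glyme (5 mol %), Cp2ZrCl2 (1.2 equiv), Bu4NBr, DMF, undivided cell, Al anode, Ni-foam cathode, constant current, rt, slow addition of 9; aqueous work-up
Reagents that add atoms: none
Why: The step is a Nozaki–Hiyama–Kishi alkenyl–aldehyde addition run in its chromium-catalytic electrochemical form: zerovalent nickel (made from NiCl2 by divalent chromium) inserts into the C–I bond of the Z-iodoalkene with retention, the alkenyl group passes to trivalent chromium, the alkenylchromium adds to the tethered aldehyde, Cp2ZrCl2 takes over the alkoxide, and the cathode returns trivalent to divalent chromium while the aluminium anode is consumed. The closest known reaction type is the intramolecular Nozaki–Hiyama–Kishi carbocyclisation of iodoalkenyl aldehydes to cyclohex-2-enols. The six-membered carbocycle closes by a 6-exo-trig addition to the C=O group with the nucleophilic alkene carbon inside the new ring, which only the Z-alkene permits. The new carbinol centre (C8 of 10, C6 of the target) is controlled by the adjacent spiro-oxirane centre: in the half-chair transition state with the OMe and OBz groups equatorial, the alkenyl carbon attacks anti to the oxirane C–O bond (Felkin–Anh, Re face of the aldehyde) and the metal-bound oxygen sits pseudo-equatorial, trans to the oxirane oxygen. The step needs this face selectivity and chemoselectivity for the aldehyde over the oxirane and the benzoate; the first rests on the stereocentre set in step 5, the second on the low basicity and aldehyde selectivity of alkenylchromium reagents and on the small standing amount of chromium.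

Step 8
Reactants: 10 (3S,4S,5R,8R)-8-hydroxy-4-methoxy-1-oxaspiro[2.5]oct-6-en-5-yl benzoate
Product: 12 [(1R,2S,3R,6R)-3-(benzoyloxy)-2-methoxy-7-oxabicyclo[4.1.0]hept-4-en-1-yl]methyl benzoate, via fused-oxirane primary alcohol 11 (not isolated)
Conditions: tBuOK (0.2 equiv), THF, 0 °C; then pyridine, BzCl, DMAP (cat.), 0 °C to rt
Reagents that add atoms: benzoyl chloride, O=C(Cl)c1ccccc1
Why: Payne rearrangement followed by acylation, in which the C8 alkoxide attacks the spiro carbon anti to the oxirane oxygen (intramolecular SN2, inversion at that carbon, retention at the carbinol carbon), the equilibrium should favour the trisubstituted fused oxirane with the primary alcohol, and benzoylation of that alcohol gives the target, a benzoyl shift between the C3 and CH2 oxygens leading to the same dibenzoate.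

**Compound list**

1 | ethyl (2Z)-3-iodoprop-2-enoate | CCOC(=O)/C=C\I | starting material
2 | (2Z)-3-iodoprop-2-enal | O=C/C=C\I | intermediate
3 | 3-methoxy-2-methylprop-1-ene | COCC(C)=C | starting material
4 | [(Z)-3-methoxy-2-methylallyl]diisopinocampheylborane (isopinocampheyl groups from (+)-α-pinene) | CO/C=C(/C)CB([C@@H]1C[C@@H]2C[C@H]([C@H]1C)C2(C)C)[C@@H]1C[C@@H]2C[C@H]([C@H]1C)C2(C)C | intermediate (not isolated)
5 | (1Z,3R,4R)-1-iodo-4-methoxy-5-methylhexa-1,5-dien-3-ol | CO[C@@H]([C@H](O)/C=C\I)C(C)=C | intermediate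
6 | (1Z,3R,4R)-1-iodo-4-methoxy-5-methylhexa-1,5-dien-3-yl benzoate | CO[C@@H]([C@H](OC(=O)c1ccccc1)/C=C\I)C(C)=C | intermediate
7 | (1Z,3R,4R)-5-(hydroxymethyl)-1-iodo-4-methoxyhexa-1,5-dien-3-yl benzoate | CO[C@@H]([C@H](OC(=O)c1ccccc1)/C=C\I)C(=C)CO | intermediate
8 | (1S,2R,3Z)-1-[(2R)-2-(hydroxymethyl)oxiran-2-yl]-4-iodo-1-methoxybut-3-en-2-yl benzoate | CO[C@@H]([C@H](OC(=O)c1ccccc1)/C=C\I)[C@@]1(CO)CO1 | intermediate
9 | (1S,2R,3Z)-1-[(2R)-2-formyloxiran-2-yl]-4-iodo-1-methoxybut-3-en-2-yl benzoate | CO[C@@H]([C@H](OC(=O)c1ccccc1)/C=C\I)[C@@]1(C=O)CO1 | intermediate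
10 | (3S,4S,5R,8R)-8-hydroxy-4-methoxy-1-oxaspiro[2.5]oct-6-en-5-yl benzoate | CO[C@H]1[C@H](OC(=O)c2ccccc2)C=C[C@@H](O)[C@@]12CO2 | intermediate
11 | (1R,2S,3R,6R)-1-(hydroxymethyl)-2-methoxy-7-oxabicyclo[4.1.0]hept-4-en-3-yl benzoate | CO[C@H]1[C@H](OC(=O)c2ccccc2)C=C[C@H]2O[C@]21CO | intermediate (not isolated)
12 | [(1R,2S,3R,6R)-3-(benzoyloxy)-2-methoxy-7-oxabicyclo[4.1.0]hept-4-en-1-yl]methyl benzoate | CO[C@H]1[C@H](OC(=O)c2ccccc2)C=C[C@H]2O[C@]21COC(=O)c1ccccc1 | target

**Step count**

Total step count: 8. Longest linear sequence: 8 steps (1 to 12); compound 3 enters at step 2.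

**Steps most likely to fail**

Step 7. The alkenyl group may add to the wrong face of the aldehyde, and the spiro-oxirane may be opened by aluminium or chromium halides before the ring closes. The fallback sets out from 9 and comes back at 10, and it fixes the carbinol configuration by inversion instead of by the addition. The ring is closed with stoichiometric CrCl2 and catalytic NiCl2 in DMSO, without electrolysis and hence without aluminium salts. If the C8 epimer, (3S,4S,5R,8S)-8-hydroxy-4-methoxy-1-oxaspiro[2.5]oct-6-en-5-yl benzoate F1, is what forms, its hydroxyl is inverted by a Mitsunobu reaction (PPh3, DIAD, 4-nitrobenzoic acid) to (3S,4S,5R,8R)-5-(benzoyloxy)-4-methoxy-1-oxaspiro[2.5]oct-6-en-8-yl 4-nitrobenzoate F2. Mild methanolysis (K2CO3, MeOH, 0 °C) then removes the more electrophilic 4-nitrobenzoate and gives 10.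

Step 8. The oxirane migration may be incomplete when the acylating agent is added, so that the unrearranged secondary alcohol is benzoylated, or benzoate may be passed between molecules by the alkoxide. The fallback sets out from 10 and comes back at 12, and it replaces trapping in the flask by a thermodynamic equilibration with full deacylation. NaOH in tBuOH–H2O hydrolyses the C5 benzoate and lets the Payne equilibrium settle, giving the diol (1R,2S,3R,6R)-1-(hydroxymethyl)-2-methoxy-7-oxabicyclo[4.1.0]hept-4-en-3-ol F3. F3 is isolated and purified, and both hydroxyls are then benzoylated (BzCl, pyridine, DMAP) to 12.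

Step 2. Lithiation of 3 may occur at the methyl group instead of the OCH2 group, and the 2-methyl-substituted borane may give lower syn- or enantioselectivity than the parent reagent. The fallback sets out from 2 and comes back at 5, and it builds the C2–C3 bond by an auxiliary-controlled aldol reaction. Evans syn glycolate aldol reaction of 2 with (4S)-4-benzyl-3-(methoxyacetyl)-1,3-oxazolidin-2-one (Bu2BOTf, Et3N, −78 °C) gives (4S)-4-benzyl-3-[(2S,3R,4Z)-3-hydroxy-5-iodo-2-methoxypent-4-enoyl]-1,3-oxazolidin-2-one F4. Transamidation (MeNHOMe·HCl, AlMe3) gives the Weinreb amide (2S,3R,4Z)-3-hydroxy-5-iodo-N,2-dimethoxy-N-methylpent-4-enamide F5. MeMgBr gives the methyl ketone (3S,4R,5Z)-4-hydroxy-6-iodo-3-methoxyhex-5-en-2-one F6, and Wittig methylenation (Ph3P=CH2, THF, low temperature) gives 5.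

**Further compounds**

F1 | step 7 | (3S,4S,5R,8S)-8-hydroxy-4-methoxy-1-oxaspiro[2.5]oct-6-en-5-yl benzoate | CO[C@H]1[C@H](OC(=O)c2ccccc2)C=C[C@H](O)[C@@]12CO2
F2 | step 7 | (3S,4S,5R,8R)-5-(benzoyloxy)-4-methoxy-1-oxaspiro[2.5]oct-6-en-8-yl 4-nitrobenzoate | CO[C@H]1[C@H](OC(=O)c2ccccc2)C=C[C@@H](OC(=O)c2ccc(cc2)[N+](=O)[O-])[C@@]12CO2
F3 | step 8 | (1R,2S,3R,6R)-1-(hydroxymethyl)-2-methoxy-7-oxabicyclo[4.1.0]hept-4-en-3-ol | CO[C@H]1[C@H](O)C=C[C@H]2O[C@]21CO
F4 | step 2 | (4S)-4-benzyl-3-[(2S,3R,4Z)-3-hydroxy-5-iodo-2-methoxypent-4-enoyl]-1,3-oxazolidin-2-one | CO[C@@H]([C@H](O)/C=C\I)C(=O)N1[C@@H](Cc2ccccc2)COC1=O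
F5 | step 2 | (2S,3R,4Z)-3-hydroxy-5-iodo-N,2-dimethoxy-N-methylpent-4-enamide | CO[C@@H]([C@H](O)/C=C\I)C(=O)N(C)OC
F6 | step 2 | (3S,4R,5Z)-4-hydroxy-6-iodo-3-methoxyhex-5-en-2-one | CO[C@@H]([C@H](O)/C=C\I)C(C)=O
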